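Ring A is cut across a2–a3 and a4–a5. The feature exploited is its contiguous a5(Br)–a6(OMe)–a1(OAr)–a2(Br) run. This run is the C5–C4–C3–C2 pattern of a 2,5-dibromo-3,4-dioxygenated thiophene, and a3(Br)–a4(H) amounts to a masked bromoacetylene. In one operation the thiophene 1,1-dioxide and (Z)-1-bromo-2-ethoxyethene undergo inverse-demand Diels–Alder addition, SO2 extrusion and acid-induced ethanol loss. This makes both bonds and the pentasubstituted arene. The precursor already carries ring B dibrominated and O-acetylated, so its aryloxy group is a far weaker donor than methoxy. Only deacetylation follows.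

Key step: step 6

**Atom labels**
- Ring A: a1 (C–O of the diaryl ether), a2 (Br), a3 (Br), a4 (H), a5 (Br), a6 (OMe).
- Ring B: b1 (C–O of the diaryl ether), b2 (C–OH), b3 (Br), b4 (H), b5 (Br), b6 (H).
- Thiophene C2/C3/C4/C5 become a2/a1/a6/a5.
- The target has no stereocentre.

**Design points**
- **Mode of aromatisation.** The cyclohexadiene left after SO2 loss carries H/Br on a3 and H/OEt on a4, and bromide is the better leaving group. With base, or on uncontrolled heating, HBr loss would give an ethoxyarene without the a3 bromine. Aromatisation is therefore triggered by acid, which activates only the ether oxygen.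
- **Ring B before the key step.** An unbrominated ring B with an alkyl-type protecting group would be an electron-rich target for the sulfur oxidant. It would also leave only a small donor gap between the two ring-A oxygens. Bromination at b3 and b5 and O-acetylation beforehand widen that gap, which improves orientation, electron demand of the diene and the choice of leaving group. The endgame is then one mild step.
- **No free phenol beside the sulfone diene.** A free phenol could add to the methoxy-bearing carbon and close a dioxine ring, so it is acetylated before the oxidation.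
- **Allyl ether for the copper coupling.** It is removed under neutral conditions while the molecule still has no C–Br bond.

Assumption: the two transient intermediates of the key step are racemic. They are drawn as one enantiomer of the endo adduct, and their configuration has no bearing on the achiral arene.

Step 1
Reactants: 1 3,4-dibromothiophene
Product: 2 3-bromo-4-methoxythiophene
Conditions: NaOCH3 (1.1 equiv), CuBr (10 mol %), MeOH–NMP, 105 °C
Reagents that add atoms: sodium methoxide, [Na+].[O-]C
Why: Copper-catalysed Ullmann-type alkoxylation of a 3-bromothiophene is established chemistry, and with about one equivalent of methoxide it can be held at the mono-ether because the first methoxy group enriches the ring and slows substitution of the second bromide, leftover 1 and any diether being removed by distillation.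

Step 2
Reactants: 2 3-bromo-4-methoxythiophene; 3 2-(allyloxy)phenol
Product: 4 3-[2-(allyloxy)phenoxy]-4-methoxythiophene
Conditions: CuI (10 mol %), picolinic acid (20 mol %), K3PO4 (2 equiv), DMSO, 90 °C
Reagents that add atoms: none
Why: Ullmann diaryl ether synthesis with the CuI–picolinic acid system, which suits ortho-substituted phenols and heteroaryl bromides; 2 holds the only C–halogen bond in the flask and the allyl ether is inert to phosphate base far below Claisen temperatures.

Step 3
Reactants: 4 3-[2-(allyloxy)phenoxy]-4-methoxythiophene
Product: 5 2-[(4-methoxythiophen-3-yl)oxy]phenol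
Conditions: Pd(PPh3)4 (3 mol %), morpholine (3 equiv), THF, rt
Reagents that add atoms: none
Why: Tsuji–Trost-type deallylation, in which zerovalent palladium ionises the aryl allyl ether to a π-allyl complex that morpholine intercepts; the medium is neutral, so the acid-sensitive dioxythiophene is untouched, and no C–Br bond exists yet, so oxidative addition cannot compete.

Step 4
Reactants: 5 2-[(4-methoxythiophen-3-yl)oxy]phenol
Product: 7 2,4-dibromo-6-[(2,5-dibromo-4-methoxythiophen-3-yl)oxy]phenyl acetate, via tetrabromophenol 6 (not isolated)
Conditions: NBS (4.05 equiv), MeCN, −10 °C → rt, dark; then pyridine, Ac2O (3 equiv), DMAP (cat.), rt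
Reagents that add atoms: N-bromosuccinimide, O=C1CCC(=O)N1Br; acetic anhydride, CC(=O)OC(C)=O
Why: Electrophilic aromatic bromination followed by O-acylation in the same flask: the four most nucleophilic C–H sites are exactly the four needed (both thiophene α-carbons, then b5 para and b3 ortho to the free hydroxyl), NBS keeps the medium free of the HBr that degrades 2,5-dibromo-3,4-dioxythiophenes, and immediate acetylation avoids isolating the oxidation-prone phenol 6.

Step 5
Reactants: 7 2,4-dibromo-6-[(2,5-dibromo-4-methoxythiophen-3-yl)oxy]phenyl acetate
Product: 8 2,4-dibromo-6-[(2,5-dibromo-4-methoxy-1,1-dioxidothiophen-3-yl)oxy]phenyl acetate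
Conditions: dimethyldioxirane (3 equiv, in acetone), CH2Cl2, −20 → 0 °C; used promptly, no nucleophilic solvents
Reagents that add atoms: dimethyldioxirane, CC1(C)OO1
Why: Oxidation of a thiophene to its 1,1-dioxide with neutral, anhydrous dimethyldioxirane, the usual choice for halogenated thiophenes that respond poorly to peracids; ring B is deactivated by two bromines and the acetate, no benzylic or allylic C–H is left to oxidise, and full substitution of the ring prevents dimerisation of the dioxide.

Step 6
Reactants: 8 2,4-dibromo-6-[(2,5-dibromo-4-methoxy-1,1-dioxidothiophen-3-yl)oxy]phenyl acetate; 9 (Z)-1-bromo-2-ethoxyethene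
Product: 12 2,4-dibromo-6-(2,3,5-tribromo-6-methoxyphenoxy)phenyl acetate, via bridged sulfone adduct 10 (not isolated), via cis-bromoethoxycyclohexadiene 11 (not isolated)
Conditions: 9 (5 equiv), PhMe, sealed tube, 100 °C; excess 9 evaporated; then camphor-10-sulfonic acid (20 mol %), PhMe, 60 °C; no base at any stage
Reagents that add atoms: none
Why: The non-aromatic, sulfone-activated diene 8 takes up the electron-rich alkene 9 in a concerted but asynchronous inverse-electron-demand [4+2] cycloaddition that makes a2–a3 and a4–a5, the bridged sulfone 10 loses SO2 by cheletropic extrusion at the reaction temperature, and the added acid ionises the a4–OEt bond of 11 to an arenium-type cation that sheds the a3 proton. The closest known reaction type is the Diels–Alder/SO2-extrusion/elimination benzannulation of halogenated thiophene 1,1-dioxides with vinyl ethers. Ring A is closed by intermolecular [4+2] annulation, four carbons (a5, a6, a1, a2) coming from the thiophene and two (a3, a4) from 9. The stereocentres of 10 and 11 follow from suprafacial addition to the Z-alkene (Br and OEt cis, endo drawn) and are all erased on aromatisation, so 12 has none. The first selectivity needed is orientation: the nucleophilic CHBr carbon of 9 (β to oxygen) must bond to a2, which is favoured because the methoxy group pushes electron density onto a5 much more strongly than the acetoxy-dibromophenoxy group does onto a2, so that a2 is the more electrophilic terminus and the negative charge building up at a1 sits next to the weaker π-donor. The second is the mode of aromatisation, in which ethanol and not HBr must leave: base is excluded, acid activates only the ether oxygen, and the cation from C–OEt ionisation is conjugated to the a6 methoxy group, whereas bromide ionisation at a3 could lean only on the poor aryloxy donor at a1.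

Step 7
Reactants: 12 2,4-dibromo-6-(2,3,5-tribromo-6-methoxyphenoxy)phenyl acetate
Product: 13 2,4-dibromo-6-(2,3,5-tribromo-6-methoxyphenoxy)phenol (target)
Conditions: K2CO3 (1.5 equiv), MeOH–THF, 0 °C → rt; dilute aqueous HCl work-up
Reagents that add atoms: none
Why: Base-mediated methanolysis of an aryl acetate whose leaving group is a stabilised dibromophenoxide, so it runs at or below room temperature, where the aryl bromides, the methyl ether and the diaryl ether are inert.

**Compound list**
1 | 3,4-dibromothiophene | Brc1cscc1Br | starting material
2 | 3-bromo-4-methoxythiophene | COc1cscc1Br | intermediate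
3 | 2-(allyloxy)phenol | C=CCOc1ccccc1O | starting material
4 | 3-[2-(allyloxy)phenoxy]-4-methoxythiophene | COc1cscc1Oc1ccccc1OCC=C | intermediate
5 | 2-[(4-methoxythiophen-3-yl)oxy]phenol | COc1cscc1Oc1ccccc1O | intermediate
6 | 2,4-dibromo-6-[(2,5-dibromo-4-methoxythiophen-3-yl)oxy]phenol | COc1c(Br)sc(Br)c1Oc1cc(Br)cc(Br)c1O | intermediate
7 | 2,4-dibromo-6-[(2,5-dibromo-4-methoxythiophen-3-yl)oxy]phenyl acetate | COc1c(Br)sc(Br)c1Oc1cc(Br)cc(Br)c1OC(C)=O | intermediate
8 | 2,4-dibromo-6-[(2,5-dibromo-4-methoxy-1,1-dioxidothiophen-3-yl)oxy]phenyl acetate | COC1=C(Br)S(=O)(=O)C(Br)=C1Oc1cc(Br)cc(Br)c1OC(C)=O | intermediate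
9 | (Z)-1-bromo-2-ethoxyethene | CCO/C=C\Br | starting material
10 | 2,4-dibromo-6-{[1,4,6-tribromo-5-ethoxy-3-methoxy-7,7-dioxido-7-thiabicyclo[2.2.1]hept-2-en-2-yl]oxy}phenyl acetate, racemic, 5-OEt and 6-Br both endo (cis, anti to the SO2 bridge) | CCO[C@@H]1[C@H](Br)[C@]2(Br)C(Oc3cc(Br)cc(Br)c3OC(C)=O)=C(OC)[C@@]1(Br)S2(=O)=O | intermediate
11 | 2,4-dibromo-6-{[2,3,5-tribromo-4-ethoxy-6-methoxycyclohexa-1,5-dien-1-yl]oxy}phenyl acetate, racemic, 3-Br and 4-OEt cis | CCO[C@@H]1[C@H](Br)C(Br)=C(Oc2cc(Br)cc(Br)c2OC(C)=O)C(OC)=C1Br | intermediate
12 | 2,4-dibromo-6-(2,3,5-tribromo-6-methoxyphenoxy)phenyl acetate | COc1c(Br)cc(Br)c(Br)c1Oc1cc(Br)cc(Br)c1OC(C)=O | intermediate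
13 | 2,4-dibromo-6-(2,3,5-tribromo-6-methoxyphenoxy)phenol | COc1c(Br)cc(Br)c(Br)c1Oc1cc(Br)cc(Br)c1O | target

Total step count: 7
Longest linear sequence: 7 (1 → 2 → 4 → 5 → 7 → 8 → 12 → 13)

**Steps most likely to fail**

Risk 1, step 6. Three things may go wrong:
- The cycloaddition may stall, because the bromo enol ether is a weak nucleophile for a diene that still carries two oxygen donors.
- Both orientations may form side by side.
- HBr may leave in place of ethanol.

The fallback sets out from 8 and takes the a3 bromine out of the cycloaddition. Compound 8 is heated with ethyl vinyl ether (CCOC=C, PhMe, sealed tube, 70 °C, then catalytic camphor-10-sulfonic acid). This is a stronger nucleophile, there is no bromide to lose, and both orientations converge after SO2 and ethanol loss on the single arene 2,4-dibromo-6-(3,6-dibromo-2-methoxyphenoxy)phenyl acetate F1. Electrophilic bromination (Br2, 1.05 equiv, AcOH–CF3CO2H, rt to 40 °C) should then enter at a3. That position is para to the methoxy group, whereas a4 is para only to the deactivated aryloxy group. Ring B is shut down by two bromines and the acetate. The route is rejoined at 12.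

Risk 2, step 5. The second oxygen transfer to sulfur may be so slow that the oxidant turns to the enol-ether-like C=C bonds of the ring and degrades it.

The fallback sets out from 7 and asks for one oxygen transfer only. m-CPBA (1 equiv) with BF3·OEt2 in CH2Cl2 at −20 °C should stop at the fully substituted, non-dimerising thiophene 1-oxide, 2,4-dibromo-6-[(2,5-dibromo-4-methoxy-1-oxidothiophen-3-yl)oxy]phenyl acetate F2. Thiophene 1-oxides are more reactive Diels–Alder dienes than the dioxides. Reaction with 9 (PhMe, rt to 60 °C) on the face syn to S=O should give the bridged sulfoxide 2,4-dibromo-6-{[1,4,6-tribromo-5-ethoxy-3-methoxy-7-oxido-7-thiabicyclo[2.2.1]hept-2-en-2-yl]oxy}phenyl acetate F3. Heating in PhMe at 110 °C expels sulfur monoxide. The route is rejoined at 11, which the acid stage of step 6 converts into 12.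

Risk 3, step 2. The copper catalyst may turn over poorly with an electron-rich, ortho-substituted bromothiophene and an ortho-substituted phenol. Hydrodebromination and oxidation of the phenol would then take over.

The fallback sets out from 2 and reverses the role of the thiophene. Bromine–lithium exchange (n-BuLi, Et2O, −78 °C), B(OiPr)3 and mild acid give (4-methoxythiophen-3-yl)boronic acid F4. This is joined to 3 by Chan–Lam oxidative coupling with divalent copper (Cu(OAc)2, pyridine, 4 Å sieves, air, CH2Cl2, rt). The route is rejoined at 4.

**Further compounds**
F1 | step 6 | 2,4-dibromo-6-(3,6-dibromo-2-methoxyphenoxy)phenyl acetate | COc1c(Br)ccc(Br)c1Oc1cc(Br)cc(Br)c1OC(C)=O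
F2 | step 5 | 2,4-dibromo-6-[(2,5-dibromo-4-methoxy-1-oxidothiophen-3-yl)oxy]phenyl acetate (configurationally labile at sulfur) | COC1=C(Br)S(=O)C(Br)=C1Oc1cc(Br)cc(Br)c1OC(C)=O
F3 | step 5 | 2,4-dibromo-6-{[1,4,6-tribromo-5-ethoxy-3-methoxy-7-oxido-7-thiabicyclo[2.2.1]hept-2-en-2-yl]oxy}phenyl acetate, racemic, 5-OEt and 6-Br endo, S=O on the side of C5–C6 | CCO[C@@H]1[C@H](Br)[C@]2(Br)C(Oc3cc(Br)cc(Br)c3OC(C)=O)=C(OC)[C@@]1(Br)[S@@]2=O
F4 | step 2 | (4-methoxythiophen-3-yl)boronic acid | COc1cscc1B(O)O
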